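**Structural features**

Compound 15 is an achiral benzophenone. Ring A is a 2-hydroxy-4,6-dimethoxyphenyl group, ring B is the benzo ring of a 2,2-dimethyl-2H-chromene (ring C is the pyran), and the ketone carbon joins ring A C1 to chromene C5. Ring B is 1,3,5-functionalised: the ketone on C5, a free hydroxyl on C7 and the pyran oxygen on C8a. The pyran is fused at C4a, the carbon between C5 and C8a, while C8 between the two oxygens remains a C–H. There is no stereocentre; isomerism appears only in intermediates and is erased. Fragile elements are the 2H-chromene (an acid-labile allylic aryl ether with a reducible alkene), the tertiary propargyl ether that precedes it, and the electron-rich ring A, which is easily halogenated and whose hindered, twisted ketone can be lost by protodeacylation in hot strong acid. The difficulty is threefold: the di-ortho-substituted diaryl ketone, the distinction of one ring A oxygen out of three and one ring B oxygen out of two, and fusion of the pyran at C4a and not at C8. The key step uses the meta relation of C5 to the oxygens on C7 and C8a, which is the relation of C5 to the two carbonyls of a 5-acylcyclohexane-1,3-dione, so ring B can be assembled from acyclic carbonyl compounds around a ketone already bonded to ring A.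

**Logic of the disconnections**

15 to 13: the pyran bonds C4–C4a and O1–C2 are cut and the ether bond from the ring B oxygen to the quaternary carbon is restored. One thermal operation without reagents then builds ring C last, so no earlier step has to tolerate the chromene. The forward step must send the sigmatropic shift to the ring B carbon next to the ketone and not to the carbon between the two oxygens.

13 to 11 and 12: the aryl ether O–C bond is cut. This removes the whole C5 unit as a commercial electrophile and leaves a triol. The forward step must etherify only one of two equivalent ring B hydroxyls and leave the hydrogen-bonded ring A hydroxyl alone.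

11 to 10: the methyl group on the ring A oxygen ortho to the ketone is put back. A symmetric trimethoxy ring A needs no protecting-group differentiation earlier and carries no phenol that could add to an electrophilic alkene. The forward step must remove exactly one ortho methyl, and must do so before any acid-labile group exists.

10 to 9: two hydrogens are returned to ring B; no skeletal bond is cut. The saturated 1,3-dione is reachable by carbonyl condensation, whereas the aromatic ketone is hindered to make by aryl–acyl bond formation. The forward step must dehydrogenate without reducing the diaryl ketone and without electrophilic attack on ring A.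

9 to 7 (through 8): carboxyl groups are re-attached at C4a and C6. They are the activating groups that make both annulation partners sufficiently acidic and electrophilic. The forward step must hydrolyse and decarboxylate under acid mild enough to keep the aryl ketone.

7 to 4 and 5 (key disconnection): ring B bonds C5–C6 and C7–C8 are cut. This opens ring B into a three-carbon nucleophile and a triply activated alkene that already carries ring A and the ketone. The forward step needs conjugate addition at the aroyl-bearing carbon and then closure through the acetyl methyl, in preference to any reaction at the 1,4-dicarbonyl array. In 4 all ring A oxygens are kept as methyl ethers and both esters are methyl esters matched to methoxide, so no phenol can cyclise onto the alkene and ester exchange is degenerate.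

4 to 2 and 3: the alkene C4a=C5 is cut. This separates a one-carbon aldehyde electrophile from a commercial β-keto ester. The forward step must condense once at the aldehyde carbon and stop before a second addition.

2 to 1: the aldehyde carbon is returned to a methyl group. The acetophenone is commercial and already contains the hindered aryl–carbonyl bond, so that bond never has to be made. The forward step must oxidise the methyl group without attacking the electron-rich ring.

**Other disconnections considered**

Alternative 1: Both bonds at the carbonyl carbon are cut, giving 2-iodo-1,5-dimethoxy-3-(methoxymethoxy)benzene A1, the chromen-5-yl boronate A2 (taken here as the pinacol ester) and carbon monoxide A3. The forward key step is a three-component carbonylative Suzuki–Miyaura coupling under Pd(OAc)2 with di(1-adamantyl)butylphosphine, giving the bis-MOM ketone A4; mild acid then removes both MOM groups to reach 15.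
- In its favour: it is the most convergent plan. The ketone is made last, so no step has to tolerate it. It avoids both the high-temperature dehydrogenation and the Lewis-acid demethylation. On these points it is better than the chosen plan.
- Against it: A1 has two ortho substituents, which slow oxidative addition to zerovalent palladium and acyl transfer, and direct biaryl coupling without A3 competes. A toxic gas is needed. The final deprotection exposes the chromene to acid.
- A2 must itself come from a 3,5-dioxygenated aryl halide by statistical mono-propargylation and a propargyl Claisen cyclisation with the same regiochemical question. Those two problems are therefore equal in kind, though better placed on early, cheap material.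
- Step economy: about two steps to A1, about four to A2, then coupling and deprotection. The total is about equal to the chosen plan and the longest linear sequence is shorter.
- The chosen plan is preferred because it never forms a bond between two hindered arenes at a metal and keeps acid away from the finished chromene.

Alternative 2: The bonds from ring A C1 to the carbonyl carbon and from ring A C2 to oxygen are cut. In the forward step CsF releases an aryne from 3,5-dimethoxy-2-(trimethylsilyl)phenyl trifluoromethanesulfonate A5 and a nitrile oxide from N-hydroxy-3,5-bis(methoxymethoxy)benzenecarboximidoyl chloride A6. Their [3+2] cycloaddition gives the benzisoxazole A7. Reductive N–O cleavage and imine hydrolysis should give the ketone A8, and MOM removal then gives compound 11 of the chosen route.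
- In its favour: the ortho-hydroxy ketone of ring A emerges already distinguished from the two methyl ethers, so no selective demethylation is needed. The methoxy group next to the aryne directs the oxygen terminus to the distal carbon. Ring B is aromatic throughout. On these three points it is better than the chosen plan.
- Against it: A5 and A6 each need several steps. The nitrile oxide can dimerise. Hydrolysis of a hindered, hydrogen-bonded diaryl ketimine is slow.
- Ring B arrives symmetric, so the mono-etherification and Claisen regiochemistry of steps 7 and 8 remain unchanged; the endgame is equal.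
- Step economy: roughly eleven to twelve steps in total against eight, so it is worse on length.

Alternative 3: Ring B bonds C5–C6 and C4a–C8a are cut. The forward step is a thermal Diels–Alder reaction of 1-methoxy-1,3-bis(trimethylsilyloxy)buta-1,3-diene A9 with the ynal A10, with loss of methanol on mild acidic work-up, giving the benzaldehyde A11.
- In its favour: the formyl carbon sits on C4a and becomes C4 of the pyran, and the two ring B hydroxyls are differentiated (one chelated to the aldehyde). Pyran regiochemistry is therefore fixed by construction and no statistical etherification is needed. On this it is better than the chosen plan.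
- It reaches the arene oxidation level directly and needs no ring A demethylation; here it is equal or better.
- Against it: A10 takes several steps and A9 is moisture-sensitive. After the cycloaddition the pyran must be built from the aldehyde over two or three steps, the silyl ether removed, the doubly benzylic carbinol oxidised to the ketone, and the MOM group removed. The carbinol, flanked by two electron-rich rings and an ortho formyl group, is prone to ionisation and lactol formation.
- Both plans build ring B from acyclic material and both form C5–C6. The alternative costs about eleven to twelve linear steps and more redox and protecting-group changes, so the chosen plan is better on step economy and on robustness of intermediates.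

Key step: step 3

Remark: 4 is used as its E/Z mixture and 6, 7 and 8 as mixtures of diastereomers and keto–enol forms; all of this isomerism is gone after step 5, and 15 has no stereocentre.

**Route**

Step 1
Reactants: 1 1-(2,4,6-trimethoxyphenyl)ethanone
Product: 2 2-oxo-2-(2,4,6-trimethoxyphenyl)acetaldehyde
Conditions: SeO2 (1.2 equiv), 1,4-dioxane/H2O, 100 °C; filtration; toluene azeotrope
Reagents that add atoms: selenium dioxide, O=[Se]=O
Why: Riley oxidation of an aryl methyl ketone through its enol to the α-keto aldehyde; there is no other enolisable or allylic C–H, and the acyl group lowers the reactivity of the two free ring positions toward the weakly electrophilic selenium reagent; azeotropic drying delivers the free aldehyde for the condensation.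

Step 2
Reactants: 2 2-oxo-2-(2,4,6-trimethoxyphenyl)acetaldehyde; 3 methyl 3-oxobutanoate
Product: 4 methyl 2-acetyl-4-oxo-4-(2,4,6-trimethoxyphenyl)but-2-enoate (E/Z mixture)
Conditions: piperidine (5 mol %), AcOH (10 mol %), 4 Å MS, CH2Cl2, 0 °C to rt
Reagents that add atoms: none
Why: Knoevenagel condensation at the aldehyde carbon, which is far more electrophilic than the shielded, twisted aryl ketone; equimolar 3, low temperature and water removal should limit a second conjugate addition of 3; alkene geometry is irrelevant because it is lost in step 3, and 4 is used without storage.

Step 3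
Reactants: 4 methyl 2-acetyl-4-oxo-4-(2,4,6-trimethoxyphenyl)but-2-enoate; 5 dimethyl propanedioate
Product: 7 dimethyl 4,6-dioxo-2-(2,4,6-trimethoxybenzoyl)cyclohexane-1,3-dicarboxylate (stereoisomer and enol mixture), via open-chain Michael adduct 6 (not isolated)
Conditions: 5 (1.05 equiv), NaOMe (2.2 equiv), MeOH, 0 °C, then 65 °C; cold 1 M HCl to pH 3
Reagents that add atoms: none
Why: Sodio-malonate adds in conjugate fashion to the alkene carbon of 4 that bears the aroyl group, because that carbon is β to both the acetyl and the ester carbonyl and the charge arrives on the acetoacetate carbon; this forms C5–C6 and gives 6. Under equilibrating methoxide at reflux the acetyl methyl of 6 is deprotonated reversibly and its enolate carbon acylates one malonate ester with loss of methoxide, forming C7–C8. Ring B thus closes in the 6-exo-trig sense, the enolate carbon attacking an ester carbonyl whose C=O lies outside the new ring. The closest known reaction type is the Michael–Claisen annulation of malonates with enones to cyclohexane-1,3-diones, and the same open-chain adduct is the one through which alkylidene malonates and acetoacetates give 4,6-bis(alkoxycarbonyl)cyclohexane-1,3-diones. Closure is pulled forward by deprotonation of the strongly acidic product. The three sp3 centres of 7 equilibrate under the conditions and are all removed in steps 4 and 5, so no stereocontrol is needed. The required selectivities are the Michael regiochemistry, secured by double activation of the attacked carbon and full substitution of the other, and Claisen closure in preference to aldol attack or hemiketal and furan formation at the aryl ketone, secured by the two ortho methoxy groups that twist and shield that carbonyl and by keeping the medium basic until a cold acidic quench. Sodio-malonate is formed first and 4 added at 0 °C, so free methoxide does not meet the alkene or the acetyl group.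

Step 4
Reactants: 7 dimethyl 4,6-dioxo-2-(2,4,6-trimethoxybenzoyl)cyclohexane-1,3-dicarboxylate
Product: 9 5-(2,4,6-trimethoxybenzoyl)cyclohexane-1,3-dione, via bis-β-keto acid 8 (not isolated)
Conditions: NaOH (2 M aq.), MeOH, 60 °C; then HCl to pH 2–3, 60 °C
Reagents that add atoms: none
Why: Saponification of both β-keto esters gives 8, which loses two molecules of CO2 through the cyclic β-keto acid pathway on gentle acidification and warming; the enolised dione anion resists retro-Claisen cleavage in base, and only mild acid is used so the electron-rich aryl ketone is not protodeacylated.

Step 5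
Reactants: 9 5-(2,4,6-trimethoxybenzoyl)cyclohexane-1,3-dione
Product: 10 (3,5-dihydroxyphenyl)(2,4,6-trimethoxyphenyl)methanone
Conditions: Pd/C (10 wt % Pd), diglyme, 160 °C, N2 sweep
Reagents that add atoms: none
Why: Catalytic dehydrogenation of a cyclohexane-1,3-dione to a resorcinol; the enolised dione is one H2 short of the arene and aromatisation drives the loss; the gas sweep removes hydrogen so that transfer to the dione or the hindered diaryl ketone is limited, and no electrophilic halogen or mercury reagent is used because ring A would react with it.

Step 6
Reactants: 10 (3,5-dihydroxyphenyl)(2,4,6-trimethoxyphenyl)methanone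
Product: 11 (3,5-dihydroxyphenyl)(2-hydroxy-4,6-dimethoxyphenyl)methanone
Conditions: BCl3 (1 M in CH2Cl2, 4 equiv), CH2Cl2, −78 to 0 °C; aq. NaHCO3/MeOH work-up
Reagents that add atoms: none
Why: Chelation-directed ether cleavage: boron binds the ketone oxygen and one ortho methoxy oxygen and chloride removes that methyl; the resulting six-membered aryloxyboron chelate occupies the carbonyl, so the second ortho and the para methyl ether should remain; excess BCl3 covers the ring B phenols, which return on hydrolysis, and the step is placed before any propargyl ether or pyran exists.

Step 7
Reactants: 11 (3,5-dihydroxyphenyl)(2-hydroxy-4,6-dimethoxyphenyl)methanone; 12 3-chloro-3-methylbut-1-yne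
Product: 13 (2-hydroxy-4,6-dimethoxyphenyl)[3-hydroxy-5-(2-methylbut-3-yn-2-yloxy)phenyl]methanone
Conditions: 12 (0.8 equiv), DBU (1.1 equiv), CuCl2·2H2O (1 mol %), MeCN, 0 °C
Reagents that add atoms: none
Why: Copper-catalysed propargylic etherification of a phenoxide by a tertiary propargylic chloride, the standard entry to aryl 1,1-dimethylpropargyl ethers; the ring B phenols are more acidic and less hindered than the hydrogen-bonded ring A phenol, and because the two ring B hydroxyls are equivalent 12 is the limiting reagent, with unreacted 11 recovered and recycled.

Step 8
Reactants: 13 (2-hydroxy-4,6-dimethoxyphenyl)[3-hydroxy-5-(2-methylbut-3-yn-2-yloxy)phenyl]methanone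
Product: 15 (2-hydroxy-4,6-dimethoxyphenyl)(7-hydroxy-2,2-dimethyl-2H-chromen-5-yl)methanone, via ortho-allenyl phenol 14 (not isolated)
Conditions: 1,2-dichlorobenzene, 140 °C, N2
Reagents that add atoms: none
Why: Aromatic propargyl Claisen rearrangement and enolisation give 14, and a 1,5-hydrogen shift followed by 6π oxa-electrocyclisation closes the pyran, the standard route to 2,2-dimethyl-2H-chromenes; the [3,3] shift should go to the ortho carbon that is para to the free hydroxyl and adjacent to the acyl group, since meta donors direct away from themselves and meta acceptors toward themselves in aromatic Claisen rearrangements, and a neutral solvent keeps 14 from closing to a benzofuran.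

**Compound list**

1 | 1-(2,4,6-trimethoxyphenyl)ethanone | CC(=O)c1c(OC)cc(OC)cc1OC | starting material
2 | 2-oxo-2-(2,4,6-trimethoxyphenyl)acetaldehyde | O=CC(=O)c1c(OC)cc(OC)cc1OC | intermediate
3 | methyl 3-oxobutanoate | COC(=O)CC(C)=O | starting material
4 | methyl 2-acetyl-4-oxo-4-(2,4,6-trimethoxyphenyl)but-2-enoate (E/Z mixture) | COC(=O)C(C(C)=O)=CC(=O)c1c(OC)cc(OC)cc1OC | intermediate
5 | dimethyl propanedioate | COC(=O)CC(=O)OC | starting material
6 | trimethyl 4-oxo-2-(2,4,6-trimethoxybenzoyl)pentane-1,1,3-tricarboxylate (diastereomer mixture) | COC(=O)C(C(=O)OC)C(C(=O)c1c(OC)cc(OC)cc1OC)C(C(C)=O)C(=O)OC | intermediate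
7 | dimethyl 4,6-dioxo-2-(2,4,6-trimethoxybenzoyl)cyclohexane-1,3-dicarboxylate (stereoisomer and enol mixture) | COC(=O)C1C(=O)CC(=O)C(C(=O)OC)C1C(=O)c1c(OC)cc(OC)cc1OC | intermediate
8 | 4,6-dioxo-2-(2,4,6-trimethoxybenzoyl)cyclohexane-1,3-dicarboxylic acid (stereoisomer mixture) | OC(=O)C1C(=O)CC(=O)C(C(=O)O)C1C(=O)c1c(OC)cc(OC)cc1OC | intermediate
9 | 5-(2,4,6-trimethoxybenzoyl)cyclohexane-1,3-dione | O=C1CC(=O)CC(C1)C(=O)c1c(OC)cc(OC)cc1OC | intermediate
10 | (3,5-dihydroxyphenyl)(2,4,6-trimethoxyphenyl)methanone | Oc1cc(O)cc(c1)C(=O)c1c(OC)cc(OC)cc1OC | intermediate
11 | (3,5-dihydroxyphenyl)(2-hydroxy-4,6-dimethoxyphenyl)methanone | COc1cc(O)c(C(=O)c2cc(O)cc(O)c2)c(OC)c1 | intermediate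
12 | 3-chloro-3-methylbut-1-yne | CC(C)(Cl)C#C | starting material
13 | (2-hydroxy-4,6-dimethoxyphenyl)[3-hydroxy-5-(2-methylbut-3-yn-2-yloxy)phenyl]methanone | COc1cc(O)c(C(=O)c2cc(O)cc(OC(C)(C)C#C)c2)c(OC)c1 | intermediate
14 | [3,5-dihydroxy-2-(3-methylbuta-1,2-dien-1-yl)phenyl](2-hydroxy-4,6-dimethoxyphenyl)methanone | COc1cc(O)c(C(=O)c2cc(O)cc(O)c2C=C=C(C)C)c(OC)c1 | intermediate
15 | (2-hydroxy-4,6-dimethoxyphenyl)(7-hydroxy-2,2-dimethyl-2H-chromen-5-yl)methanone | COc1cc(O)c(C(=O)c2cc(O)cc3c2C=CC(C)(C)O3)c(OC)c1 | target

**Step count and least certain steps**

Total step count: 8. Longest linear sequence: 8 (from 1 to 15).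

Step 3 (key step). Most likely to go wrong: methoxide attacks the triply activated alkene or the acetyl carbonyl of 4 before malonate adds, or the enolate oxygen of the adduct adds to the aryl ketone so that a furan forms on acidification. Both follow from the 1,3,4-tricarbonyl array in 4. Fallback, setting out from 2 and returning at 7: the roles of the two partners are exchanged so that 4 is never exposed to methoxide. Knoevenagel condensation of 2 with 5 under the amine catalysis of step 2 would give dimethyl 2-[2-oxo-2-(2,4,6-trimethoxyphenyl)ethylidene]propanedioate F1, a sturdier acceptor without an enolisable acetyl group. Conjugate addition of 3 with catalytic NaOMe at 0 °C should occur at the aroyl-bearing carbon, which is activated by both esters, and give the same adduct 6. One further equivalent of NaOMe at reflux then closes 6 to 7.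

Step 5. Most likely to go wrong: the liberated hydrogen is transferred back to the dione or to the diaryl ketone (disproportionation, hydrogenolysis), or the chelating dione slows the catalyst. Fallback, setting out from 9 and returning at 10: the oxidation is done by hydride abstraction instead of on a metal surface. Me3SiOTf and Et3N in CH2Cl2 would convert 9 into [3,5-bis(trimethylsilyloxy)cyclohexa-2,4-dien-1-yl](2,4,6-trimethoxyphenyl)methanone F2. DDQ at 0 °C to rt should dehydrogenate this electron-rich cyclohexadiene to [3,5-bis(trimethylsilyloxy)phenyl](2,4,6-trimethoxyphenyl)methanone F3. Dilute aqueous HCl in THF removes the silyl groups to give 10.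

Step 7. Most likely to go wrong: a second etherification of the equivalent ring B hydroxyl runs alongside the first, and some reaction may occur at the ring A phenol, so the mono-ether is obtained only with recycling. Fallback, setting out from 9 and returning at 15: the two ring B oxygens are distinguished at the dione stage, where only one enolic hydroxyl exists.
- Benzyl alcohol with catalytic TsOH in toluene under water removal would give the vinylogous ester 3-(benzyloxy)-5-(2,4,6-trimethoxybenzoyl)cyclohex-2-en-1-one F4.
- LiN(iPr)2 and PhSeCl at −78 °C give 3-(benzyloxy)-6-(phenylselanyl)-5-(2,4,6-trimethoxybenzoyl)cyclohex-2-en-1-one F5. Oxidation with H2O2 and selenoxide elimination lead, after tautomerisation, to [3-(benzyloxy)-5-hydroxyphenyl](2,4,6-trimethoxyphenyl)methanone F6.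
- The single phenol of F6 is etherified with 12 as in step 7 to [3-(benzyloxy)-5-(2-methylbut-3-yn-2-yloxy)phenyl](2,4,6-trimethoxyphenyl)methanone F7.
- Heating as in step 8 should give [7-(benzyloxy)-2,2-dimethyl-2H-chromen-5-yl](2,4,6-trimethoxyphenyl)methanone F8.
- BCl3 with pentamethylbenzene in CH2Cl2 at −78 to −20 °C removes the benzyl group and the chelated ortho methyl together to give 15. This last step exposes the chromene to a Lewis acid at low temperature, which is why the sequence is a reserve and not the main route.

Step 8. Most likely to go wrong: the propargyl group migrates to the ring B carbon between the two oxygens, which is less hindered than the carbon next to the aroyl group, and the isomeric chromene results. Fallback, setting out from 13 and returning at 15: the undesired position is blocked sterically by a bulky donor group on the neighbouring oxygen. iPr3SiCl and imidazole in DMF should silylate the ring B hydroxyl of 13, not the chelated ring A hydroxyl, to give (2-hydroxy-4,6-dimethoxyphenyl)[3-(2-methylbut-3-yn-2-yloxy)-5-tri(propan-2-yl)silyloxyphenyl]methanone F9. Heating as in step 8 then gives (2-hydroxy-4,6-dimethoxyphenyl)[2,2-dimethyl-7-tri(propan-2-yl)silyloxy-2H-chromen-5-yl]methanone F10, since the silyl ether shields the carbon between the oxygens and still directs para. Bu4NF in THF at 0 °C releases 15.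

**Further compounds**

F1 | step 3 | dimethyl 2-[2-oxo-2-(2,4,6-trimethoxyphenyl)ethylidene]propanedioate | COC(=O)C(=CC(=O)c1c(OC)cc(OC)cc1OC)C(=O)OC
F2 | step 5 | [3,5-bis(trimethylsilyloxy)cyclohexa-2,4-dien-1-yl](2,4,6-trimethoxyphenyl)methanone | C[Si](C)(C)OC1=CC(O[Si](C)(C)C)=CC(C1)C(=O)c1c(OC)cc(OC)cc1OC
F3 | step 5 | [3,5-bis(trimethylsilyloxy)phenyl](2,4,6-trimethoxyphenyl)methanone | C[Si](C)(C)Oc1cc(O[Si](C)(C)C)cc(c1)C(=O)c1c(OC)cc(OC)cc1OC
F4 | step 7 | 3-(benzyloxy)-5-(2,4,6-trimethoxybenzoyl)cyclohex-2-en-1-one | O=C1C=C(OCc2ccccc2)CC(C1)C(=O)c1c(OC)cc(OC)cc1OC
F5 | step 7 | 3-(benzyloxy)-6-(phenylselanyl)-5-(2,4,6-trimethoxybenzoyl)cyclohex-2-en-1-one | O=C1C=C(OCc2ccccc2)CC(C(=O)c2c(OC)cc(OC)cc2OC)C1[Se]c1ccccc1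
F6 | step 7 | [3-(benzyloxy)-5-hydroxyphenyl](2,4,6-trimethoxyphenyl)methanone | Oc1cc(OCc2ccccc2)cc(c1)C(=O)c1c(OC)cc(OC)cc1OC
F7 | step 7 | [3-(benzyloxy)-5-(2-methylbut-3-yn-2-yloxy)phenyl](2,4,6-trimethoxyphenyl)methanone | C#CC(C)(C)Oc1cc(OCc2ccccc2)cc(c1)C(=O)c1c(OC)cc(OC)cc1OC
F8 | step 7 | [7-(benzyloxy)-2,2-dimethyl-2H-chromen-5-yl](2,4,6-trimethoxyphenyl)methanone | COc1cc(OC)c(C(=O)c2cc(OCc3ccccc3)cc3OC(C)(C)C=Cc23)c(OC)c1
F9 | step 8 | (2-hydroxy-4,6-dimethoxyphenyl)[3-(2-methylbut-3-yn-2-yloxy)-5-tri(propan-2-yl)silyloxyphenyl]methanone | COc1cc(O)c(C(=O)c2cc(O[Si](C(C)C)(C(C)C)C(C)C)cc(OC(C)(C)C#C)c2)c(OC)c1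
F10 | step 8 | (2-hydroxy-4,6-dimethoxyphenyl)[2,2-dimethyl-7-tri(propan-2-yl)silyloxy-2H-chromen-5-yl]methanone | COc1cc(O)c(C(=O)c2cc(O[Si](C(C)C)(C(C)C)C(C)C)cc3OC(C)(C)C=Cc23)c(OC)c1
A1 | alternative 1 | 2-iodo-1,5-dimethoxy-3-(methoxymethoxy)benzene | COCOc1cc(OC)cc(OC)c1I
A2 | alternative 1 | 2-[7-(methoxymethoxy)-2,2-dimethyl-2H-chromen-5-yl]-4,4,5,5-tetramethyl-1,3,2-dioxaborolane | COCOc1cc(B2OC(C)(C)C(C)(C)O2)c2C=CC(C)(C)Oc2c1
A3 | alternative 1 | carbon monoxide | [C-]#[O+]
A4 | alternative 1 | [2,4-dimethoxy-6-(methoxymethoxy)phenyl][7-(methoxymethoxy)-2,2-dimethyl-2H-chromen-5-yl]methanone | COCOc1cc(OC)cc(OC)c1C(=O)c1cc(OCOC)cc2OC(C)(C)C=Cc12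
A5 | alternative 2 | 3,5-dimethoxy-2-(trimethylsilyl)phenyl trifluoromethanesulfonate | COc1cc(OC)c([Si](C)(C)C)c(OS(=O)(=O)C(F)(F)F)c1
A6 | alternative 2 | N-hydroxy-3,5-bis(methoxymethoxy)benzenecarboximidoyl chloride | COCOc1cc(OCOC)cc(c1)C(Cl)=NO
A7 | alternative 2 | 3-[3,5-bis(methoxymethoxy)phenyl]-4,6-dimethoxy-1,2-benzoxazole | COCOc1cc(OCOC)cc(c1)-c1noc2cc(OC)cc(OC)c12
A8 | alternative 2 | [3,5-bis(methoxymethoxy)phenyl](2-hydroxy-4,6-dimethoxyphenyl)methanone | COCOc1cc(OCOC)cc(c1)C(=O)c1c(O)cc(OC)cc1OC
A9 | alternative 3 | 1-methoxy-1,3-bis(trimethylsilyloxy)buta-1,3-diene | COC(O[Si](C)(C)C)=CC(=C)O[Si](C)(C)C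
A10 | alternative 3 | rac-4-[tert-butyl(dimethyl)silyl]oxy-4-[2,4-dimethoxy-6-(methoxymethoxy)phenyl]but-2-ynal | COCOc1cc(OC)cc(OC)c1C(O[Si](C)(C)C(C)(C)C)C#CC=O
A11 | alternative 3 | rac-2-[[tert-butyl(dimethyl)silyl]oxy[2,4-dimethoxy-6-(methoxymethoxy)phenyl]methyl]-4,6-dihydroxybenzaldehyde | COCOc1cc(OC)cc(OC)c1C(O[Si](C)(C)C(C)(C)C)c1cc(O)cc(O)c1C=O
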